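**Retrosynthetic overview**
- The C3 stereocentre is set last, with no ring formed: the target comes from the achiral pyrano-isoflavone by a reductase-like conjugate reduction with enantioselective protonation at C3.
- Ring D (dimethylpyran) is disconnected to prenal plus the free ring B phenol of the unprotected dihydroxy-isoflavone: o-quinone methide formation, then oxa-6π electrocyclisation.
- Ring C (pyranone) is disconnected to a 2'-hydroxychalcone: isoflavone-synthase-type oxidative 1,2-aryl shift, then acetal ring closure with loss of methanol.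
- The chalcone comes from 2,4-dihydroxyacetophenone and 4-hydroxy-2-methoxybenzaldehyde by Claisen–Schmidt condensation; rings A and B are bought.
- Order of ring formation: ring C first, then ring D.

Assumption: the stereodescriptor of the given SMILES reads as 3S and this enantiomer is made; ring A = resorcinol-derived benzo ring, ring B = pendant aryl ring, ring C = pyranone ring, ring D = dimethylpyran ring.

**Step 1**
Reactants: 1 2,4-dihydroxyacetophenone; 2 4-hydroxy-2-methoxybenzaldehyde
Product: 5 (E)-1-[2-hydroxy-4-(methoxymethoxy)phenyl]-3-[2-methoxy-4-(methoxymethoxy)phenyl]prop-2-en-1-one, via mono-MOM ketone 3 (not isolated), via mono-MOM aldehyde 4 (not isolated)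
Conditions: 1 + 2 (1:1), MOMCl (2.1 equiv), K2CO3, acetone, 0 °C→rt; filter, evaporate to dryness; then KOH, EtOH–H2O, rt, 48 h; AcOH quench
Reagents that add atoms: chloromethyl methyl ether (MOMCl), COCCl
Why: The chelated 2-OH of 1 stays free while K2CO3/MOMCl caps the two para-phenols, and the crude ethers then undergo KOH-mediated Claisen–Schmidt condensation (aldol then E1cB dehydration) to the thermodynamic E-enone; no stereocentre is formed.

**Step 2**
Reactants: 5 (E)-1-[2-hydroxy-4-(methoxymethoxy)phenyl]-3-[2-methoxy-4-(methoxymethoxy)phenyl]prop-2-en-1-one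
Product: 7 7-hydroxy-3-(4-hydroxy-2-methoxyphenyl)-4H-chromen-4-one, via β-keto dimethyl acetal 6 (not isolated)
Conditions: Tl(NO3)3·3H2O (1.1 equiv), MeOH–HC(OMe)3 (3:1), rt, 3 h; filter, NaHCO3 wash, concentrate; then HCl (1.25 M in MeOH), 60 °C, 4 h
Reagents that add atoms: none
Why: Trivalent thallium attacks the enol of the methanol adduct at Cα and the electron-rich 2,4-dioxygenated ring B migrates from Cβ to Cα (thallium nitrate oxidative rearrangement of a 2'-hydroxychalcone, the laboratory counterpart of the isoflavone-synthase aryl shift) to give acetal 6, which in methanolic HCl closes ring C through the 2-methoxyisoflavanone, loses MeOH to the isoflavone and sheds both MOM groups, so the transient stereocentre of 6 is erased.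

**Step 3**
Reactants: 7 7-hydroxy-3-(4-hydroxy-2-methoxyphenyl)-4H-chromen-4-one; 8 3-methylbut-2-enal (prenal, 1.05 equiv)
Product: 9 7-hydroxy-3-(7-methoxy-2,2-dimethyl-2H-chromen-6-yl)-4H-chromen-4-one
Conditions: PhB(OH)2 (1.2 equiv), AcOH–toluene (1:4), reflux, Dean–Stark, 16 h
Reagents that add atoms: none
Why: Phenylboronic acid tethers prenal to the ring B phenol and delivers it to C5' (ortho to OH, para to OMe, less hindered than C3'), the benzodioxaborin then extrudes the o-quinone methide, which closes ring D by oxa-6π electrocyclisation (phenylboronic-acid-mediated chromenylation), while the push–pull 7-OH ring is a much weaker carbon nucleophile and stays untouched; no stereocentre is formed.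

**Step 4**
Reactants: 9 7-hydroxy-3-(7-methoxy-2,2-dimethyl-2H-chromen-6-yl)-4H-chromen-4-one
Product: 12 (3S)-7-hydroxy-3-(7-methoxy-2,2-dimethyl-2H-chromen-6-yl)-2,3-dihydro-4H-chromen-4-one, via bis-silyl enol ether 10 (not isolated), via 7-O-silyl isoflavanone 11 (not isolated)
Conditions: RhCl(PPh3)3 (0.5 mol%), PhMe2SiH (2.3 equiv), toluene, 60 °C; then 3,3'-bis(2,4,6-triisopropylphenyl)-BINOL N-triflyl thiophosphoramide (5 mol%, whichever enantiomer leads to the 3S product), PhOH (1.5 equiv), toluene, −20 °C; MeOH, aq. citric acid, 0 °C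
Reagents that add atoms: none
Why: Proposed new method: RhCl(PPh3)3-catalysed 1,4-hydrosilylation puts hydride on C2 and silicon on the C4 oxygen (the 7-OH is silylated at the same time), and the resulting enol silane is protonated at C3 on one face within the chiral thiophosphoramide ion pair, phenol being the stoichiometric proton source, which sets 3S under acidic conditions that do not enolise the product (the catalyst antipode is assigned by a pilot run, both being available); the closest known reactions are rhodium-catalysed conjugate hydrosilylation of enones and Brønsted-acid-catalysed enantioselective protonation of silyl enol ethers of 2-arylcycloalkanones.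

**Compound list**
1 | 2,4-dihydroxyacetophenone | CC(=O)c1ccc(O)cc1O | starting material
2 | 4-hydroxy-2-methoxybenzaldehyde | COc1cc(O)ccc1C=O | starting material
3 | 1-[2-hydroxy-4-(methoxymethoxy)phenyl]ethan-1-one | CC(=O)c1ccc(OCOC)cc1O | intermediate
4 | 2-methoxy-4-(methoxymethoxy)benzaldehyde | COCOc1ccc(C=O)c(OC)c1 | intermediate
5 | (E)-1-[2-hydroxy-4-(methoxymethoxy)phenyl]-3-[2-methoxy-4-(methoxymethoxy)phenyl]prop-2-en-1-one | COCOc1ccc(C(=O)/C=C/c2ccc(OCOC)cc2OC)c(O)c1 | intermediate
6 | 1-[2-hydroxy-4-(methoxymethoxy)phenyl]-3,3-dimethoxy-2-[2-methoxy-4-(methoxymethoxy)phenyl]propan-1-one (racemic) | COCOc1ccc(C(=O)C(C(OC)OC)c2ccc(OCOC)cc2OC)c(O)c1 | intermediate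
7 | 7-hydroxy-3-(4-hydroxy-2-methoxyphenyl)-4H-chromen-4-one | O=C1C(c2ccc(O)cc2OC)=COc2cc(O)ccc12 | intermediate
8 | 3-methylbut-2-enal (prenal) | CC(C)=CC=O | starting material
9 | 7-hydroxy-3-(7-methoxy-2,2-dimethyl-2H-chromen-6-yl)-4H-chromen-4-one | COc1cc2OC(C)(C)C=Cc2cc1C1=COc2cc(O)ccc2C1=O | intermediate
10 | 4,7-bis{[dimethyl(phenyl)silyl]oxy}-3-(7-methoxy-2,2-dimethyl-2H-chromen-6-yl)-2H-chromene | COc1cc2OC(C)(C)C=Cc2cc1C1=C(O[Si](C)(C)c2ccccc2)c2ccc(O[Si](C)(C)c3ccccc3)cc2OC1 | intermediate
11 | (3S)-7-{[dimethyl(phenyl)silyl]oxy}-3-(7-methoxy-2,2-dimethyl-2H-chromen-6-yl)-2,3-dihydro-4H-chromen-4-one | COc1cc2c(cc1[C@H]1COc3cc(O[Si](C)(C)c4ccccc4)ccc3C1=O)C=CC(C)(C)O2 | intermediate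
12 | (3S)-7-hydroxy-3-(7-methoxy-2,2-dimethyl-2H-chromen-6-yl)-2,3-dihydro-4H-chromen-4-one | COc1cc2c(cc1[C@H]1COc3cc(O)ccc3C1=O)C=CC(C)(C)O2 | target

**Step count**
Total steps: 4. Longest linear sequence: 4 (1 or 2 → 5 → 7 → 9 → 12).

**Steps most likely to fail, with fallbacks**

Step 4 (highest risk). The enantioselective protonation has not been run on a chromanone enol silane, so the ee and the facial sense are unproven; the strong chiral acid could also attack the ring D olefin. The fallback sets out from 9 and comes back at 12.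
- The 7-OH is first masked (TIPSCl, imidazole, DMF) to give 3-(7-methoxy-2,2-dimethyl-2H-chromen-6-yl)-7-[(triisopropylsilyl)oxy]-4H-chromen-4-one F1. This is needed because a free 7-OH para to C4 would let the benzylic alcohol ionise to a quinone methide and be over-reduced.
- Asymmetric transfer hydrogenation with dynamic kinetic resolution, RuCl(p-cymene)[(S,S)-TsDPEN], HCO2H–Et3N (5:2), EtOAc, 40 °C, reduces C2=C3 and then the rapidly epimerising ketone. The S,S ligand gives the 4S carbinol, and the cis preference fixes 3S, giving cis-(3S,4S)-3-(7-methoxy-2,2-dimethyl-2H-chromen-6-yl)-7-[(triisopropylsilyl)oxy]chroman-4-ol F2.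
- Dess–Martin periodinane in CH2Cl2 at 0 °C re-oxidises C4 without touching C3 to give (3S)-3-(7-methoxy-2,2-dimethyl-2H-chromen-6-yl)-7-[(triisopropylsilyl)oxy]-2,3-dihydro-4H-chromen-4-one F3.
- HF·pyridine in THF at 0 °C removes the silyl group and returns to 12.

Step 3. The risks are competing annulation at C8 of ring A through the 7-OH, attack at C3' instead of C5', and poor solubility of the diol. The fallback sets out from 7 and comes back at 9.
- MOMCl (1.0 equiv) with K2CO3 (1.0 equiv) in acetone caps the more acidic 7-OH to give 3-(4-hydroxy-2-methoxyphenyl)-7-(methoxymethoxy)-4H-chromen-4-one F4.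
- The remaining ring B phenol is alkylated with 3-chloro-3-methylbut-1-yne (K2CO3, KI, acetone, reflux) to give 3-{2-methoxy-4-[(2-methylbut-3-yn-2-yl)oxy]phenyl}-7-(methoxymethoxy)-4H-chromen-4-one F5.
- Heating in N,N-diethylaniline at 180 °C triggers propargyl Claisen rearrangement, 1,5-H shift and the same oxa-6π closure, now intramolecular and confined to ring B, to give 3-(7-methoxy-2,2-dimethyl-2H-chromen-6-yl)-7-(methoxymethoxy)-4H-chromen-4-one F6.
- HCl in MeOH at rt removes the MOM group and returns to 9.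

Step 2. The risks are partial MOM loss while the thallium oxidant is still present, aurone formation from the free 2'-OH, and over-oxidation of the electron-rich ring B. The fallback sets out from 5 and comes back at 7.
- NaOAc in refluxing EtOH closes ring C first by oxa-Michael addition, giving the racemic flavanone 7-(methoxymethoxy)-2-[2-methoxy-4-(methoxymethoxy)phenyl]chroman-4-one F7.
- PhI(OH)OTs in MeCN at 60 °C (a trivalent iodine oxidant) effects the 2,3-aryl shift on the ring-closed ketone, and loss of a proton gives 7-(methoxymethoxy)-3-[2-methoxy-4-(methoxymethoxy)phenyl]-4H-chromen-4-one F8.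
- Methanolic HCl at 60 °C removes both MOM groups and returns to 7.

**Further compounds**
F1 | step 4 | 3-(7-methoxy-2,2-dimethyl-2H-chromen-6-yl)-7-[(triisopropylsilyl)oxy]-4H-chromen-4-one | COc1cc2OC(C)(C)C=Cc2cc1C1=COc2cc(O[Si](C(C)C)(C(C)C)C(C)C)ccc2C1=O
F2 | step 4 | cis-(3S,4S)-3-(7-methoxy-2,2-dimethyl-2H-chromen-6-yl)-7-[(triisopropylsilyl)oxy]chroman-4-ol | COc1cc2c(cc1[C@H]1COc3cc(O[Si](C(C)C)(C(C)C)C(C)C)ccc3[C@H]1O)C=CC(C)(C)O2
F3 | step 4 | (3S)-3-(7-methoxy-2,2-dimethyl-2H-chromen-6-yl)-7-[(triisopropylsilyl)oxy]-2,3-dihydro-4H-chromen-4-one | COc1cc2c(cc1[C@H]1COc3cc(O[Si](C(C)C)(C(C)C)C(C)C)ccc3C1=O)C=CC(C)(C)O2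
F4 | step 3 | 3-(4-hydroxy-2-methoxyphenyl)-7-(methoxymethoxy)-4H-chromen-4-one | COCOc1ccc2C(=O)C(=COc2c1)c1ccc(O)cc1OC
F5 | step 3 | 3-{2-methoxy-4-[(2-methylbut-3-yn-2-yl)oxy]phenyl}-7-(methoxymethoxy)-4H-chromen-4-one | COCOc1ccc2C(=O)C(=COc2c1)c1ccc(OC(C)(C)C#C)cc1OC
F6 | step 3 | 3-(7-methoxy-2,2-dimethyl-2H-chromen-6-yl)-7-(methoxymethoxy)-4H-chromen-4-one | COCOc1ccc2C(=O)C(=COc2c1)c1cc2C=CC(C)(C)Oc2cc1OC
F7 | step 2 | 7-(methoxymethoxy)-2-[2-methoxy-4-(methoxymethoxy)phenyl]chroman-4-one (racemic) | COCOc1ccc2C(=O)CC(Oc2c1)c1ccc(OCOC)cc1OC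
F8 | step 2 | 7-(methoxymethoxy)-3-[2-methoxy-4-(methoxymethoxy)phenyl]-4H-chromen-4-one | COCOc1ccc2C(=O)C(=COc2c1)c1ccc(OCOC)cc1OC
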